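- Percentage points were my unit, because the question was whether two flasks differed by more than 2 percentage points, so I reckoned each flask as one large plateau minus a small gap.

| flask | substrate | coupling partner | remark | time |
|---|---|---|---|---|
| Saturday's | 0.11 M | 1 equiv (fed, over 3.0 min) | run made earlier |  |
| Tuesday's | 0.39 M | 1 equiv (fed, over 3.0 min) | run made earlier |  |
| west | 0.25 M | 1.00 equiv (fed, over 3.0 min) |  | 30 min |
| north-east | 0.080 M | 1.00 equiv | everything together at the start | 60 min |

- Saturday's (time / min: single product / %): 2.00: 2.6; 5.00: 11.2; 10.0: 17.4; 15.0: 19.2
- Tuesday's (time / min: single product / %): 4.00: 17.8; 8.00: 20.1; 12.0: 21.0; 15.0: 20.9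

(each reading ± 0.3 percentage points)

- the winner by amount of single product, in percent of the substrate charged; "neither" if no more than 2 percentage points parts them (west / north-east / neither)
- how much single product is there at the end, in percent of the substrate charged: west
- how much single product is there at the end, in percent of the substrate charged: north-east

- Tuesday's last two readings gave a plateau P of 20.9%. Saturday's 19.2% stood lower, and extrapolating its equally spaced readings geometrically gave 19.9%.
- I doubted that lower figure. Saturday's gap to P shrank by 2.75 over its first interval and 2.03 over its second, but a scatter of 0.3 points could produce that difference, and both ratios rested on taking Tuesday's P for Saturday's plateau, so I could not tell a lower plateau from the same one. I kept the figure as a floor.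
- From Saturday's last gaps I took a pseudo-first-order time τ and defined the clock product D, τ times the substrate concentration: 46.7 M·s. That made τ 3.11 min in west and 9.72 min in north-east.
- Did τ really scale as one over concentration? Tuesday's gap at 8.00 min should have been 0.42 points, and the reading gave 0.85 points, with a scatter of 0.3 points. The clock was rough, but with D doubled, north-east's gap was still 0.96 points.
- North-east was unfed, which worried me more. Saturday's feed was shorter than its τ, at 0.424 of it, so that run was nearly batch, and I placed north-east between 19.9% and 20.9%. West I put at 20.9%. The spread of 1 point gave me "neither".
- The forecast said 20.6% (19.8% to 21.4%) for west, 19.5% (18% to 20.5%) for north-east, and neither: “The plateau is therefore almost independent of concentration.” My floor for north-east lay above its figure.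
- The flasks gave 21.1% in west and 21.3% in north-east, so neither.

    substrate + coupling partner → single product (k = 0.00960 /M/s)
    substrate + coupling partner → other mono adduct (k = 0.00490 /M/s)
    coupling partner + single product → bis adduct (k = 0.0120 /M/s)
    coupling partner + other mono adduct → bis adduct (k = 0.00470 /M/s)
    single product ⇌ isomer of the product (K = 0.470, k = 0.00550 /s)

- D left gaps of 0.0036 points in west and 0.044 points in north-east, and ten times the time left single product at 21.1% and 21.3%. The rest had not stopped. West still held 2.5% of its coupling partner and north-east 6.8%. By 600 min, north-east's coupling partner stood at 0%, its substrate had gone from 28.2% to 24.6%, and its bis adduct from 21.4% to 24.6%.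

(Readings and results come from a simulation on assumed constants; noise was put on by code.)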